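**Retrosynthetic overview**
- The strategy rests on ring B: a phenol with OH at C1, Br at C2 and C4 (ortho and para to OH), H at C3 and C5, and the ether oxygen at C6. This is the pattern a 2-aryloxyphenol adopts when brominated under hydroxyl control.
- Disconnection 1: the aromaticity of ring B and both of its C–Br bonds are traced back to 2-aryloxycyclohex-2-enone 6 and bromine.
- Disconnection 2: the diaryl ether C–O bond is made at a non-aromatic carbon, from the phenoxide of 2 and epoxy ketone 4 (opening at the alpha carbon, then loss of water).
- 2 comes from guaiacol by tribromination; 4 comes from cyclohexenone by nucleophilic epoxidation.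
- Ring order: ring A (the 2,3,4-tribromo-6-methoxyphenyl ring) is aromatic from the start; the carbocycle that becomes ring B is brought in as cyclohexenone and aromatized last.

Key step: step 4

Remark: the target has no stereocenter. Compounds 4, 5 and 7 are racemic; the SMILES of 4 and 5 show one enantiomer to fix the relative configuration only.

**Step 1**
Reactants: 1 guaiacol (2-methoxyphenol)
Product: 2 2,3,4-tribromo-6-methoxyphenol (4,5,6-tribromoguaiacol)
Conditions: Br2 (3.05 equiv), AcOH, 10 → 40 °C; aq. NaHSO3
Reagents that add atoms: bromine, BrBr
Why: Electrophilic aromatic bromination in which the hydroxyl directs to its para and ortho carbons and the methoxy group to its para carbon, so that the one carbon that is only ortho to OMe and meta to OH should stay unsubstituted when the bromine charge is held at three equivalents.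

**Step 2**
Reactants: 3 cyclohex-2-en-1-one
Product: 4 2,3-epoxycyclohexan-1-one (7-oxabicyclo[4.1.0]heptan-2-one, racemic, cis-fused)
Conditions: 30% aq. H2O2, NaOH (cat.), MeOH, 0 → 15 °C
Reagents that add atoms: hydrogen peroxide, OO
Why: Weitz–Scheffer nucleophilic epoxidation (conjugate addition of hydroperoxide, then closure of the enolate onto the O–O bond) should give the necessarily cis-fused racemic epoxide, whose two stereocenters are both erased in steps 3 and 4.

**Step 3**
Reactants: 2 2,3,4-tribromo-6-methoxyphenol; 4 2,3-epoxycyclohexan-1-one (1.5 equiv)
Product: 6 2-(2,3,4-tribromo-6-methoxyphenoxy)cyclohex-2-en-1-one, via hydroxy ketone 5 (not isolated)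
Conditions: Cs2CO3 (0.3 equiv), DMPU, 90 °C
Reagents that add atoms: none
Why: The phenoxide opens the alpha,beta-epoxy ketone by SN2 attack at the carbonyl-activated alpha carbon with inversion to the trans beta-hydroxy ketone 5, and E1cB dehydration of this aldol should give the 2-aryloxy enone, the hydroxide released re-forming phenoxide so that the base is catalytic (the known reaction of phenols with epoxy ketones to diaryl ether precursors).

**Step 4**
Reactants: 6 2-(2,3,4-tribromo-6-methoxyphenoxy)cyclohex-2-en-1-one
Product: 11 2,4-dibromo-6-(2,3,4-tribromo-6-methoxyphenoxy)phenol, via bromo enone 7 (not isolated), via dienone 8 (not isolated), via aryloxyphenol 9 (not isolated), via monobromophenol 10 (not isolated)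
Conditions: Br2 (3.3 equiv), AcOH, 20 → 60 °C; aq. Na2S2O3
Reagents that add atoms: bromine, BrBr
Why: Acid-catalysed enolization of the ketone toward C6 and bromination should give bromo enone 7, which loses hydrogen bromide across C5–C6 to the cross-conjugated dienone 8; this is the keto tautomer of phenol 9 and aromatizes by proton shift from C4 to oxygen. The closest known reaction type is the dehydrogenation of cyclohexenones to phenols by bromine or CuBr2, joined here to the ordinary ortho/para bromination of the phenol so formed. No ring is closed: the existing carbocycle is aromatized to ring B, and the C–Br bonds at C4 and then C2 of ring B are formed by electrophilic substitution directed by the new hydroxyl (through 10). No stereocenter is created, and the one in 7 is destroyed on elimination. The step needs chemoselectivity between the rings and regioselectivity within ring B: the single C–H of ring A is deactivated by three bromines, while in ring B the hydroxyl outweighs the electron-poor aryloxy oxygen, so bromine should go para and ortho to OH and the charge of three equivalents (one for oxidation, two for substitution) should stop it there.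

**Compound list**
1 | guaiacol (2-methoxyphenol) | COc1ccccc1O | starting material
2 | 2,3,4-tribromo-6-methoxyphenol (4,5,6-tribromoguaiacol) | COc1cc(Br)c(Br)c(Br)c1O | intermediate
3 | cyclohex-2-en-1-one | O=C1C=CCCC1 | starting material
4 | 2,3-epoxycyclohexan-1-one (racemic, cis-fused) | O=C1CCC[C@H]2O[C@@H]12 | intermediate
5 | trans-3-hydroxy-2-(2,3,4-tribromo-6-methoxyphenoxy)cyclohexan-1-one (racemic) | COc1cc(Br)c(Br)c(Br)c1O[C@H]1[C@H](O)CCCC1=O | intermediate (not isolated)
6 | 2-(2,3,4-tribromo-6-methoxyphenoxy)cyclohex-2-en-1-one | COc1cc(Br)c(Br)c(Br)c1OC1=CCCCC1=O | intermediate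
7 | 6-bromo-2-(2,3,4-tribromo-6-methoxyphenoxy)cyclohex-2-en-1-one (racemic) | COc1cc(Br)c(Br)c(Br)c1OC1=CCCC(Br)C1=O | intermediate (not isolated)
8 | 2-(2,3,4-tribromo-6-methoxyphenoxy)cyclohexa-2,5-dien-1-one | COc1cc(Br)c(Br)c(Br)c1OC1=CCC=CC1=O | intermediate (not isolated)
9 | 2-(2,3,4-tribromo-6-methoxyphenoxy)phenol | COc1cc(Br)c(Br)c(Br)c1Oc1ccccc1O | intermediate (not isolated)
10 | 4-bromo-2-(2,3,4-tribromo-6-methoxyphenoxy)phenol | COc1cc(Br)c(Br)c(Br)c1Oc1cc(Br)ccc1O | intermediate (not isolated)
11 | 2,4-dibromo-6-(2,3,4-tribromo-6-methoxyphenoxy)phenol | COc1cc(Br)c(Br)c(Br)c1Oc1cc(Br)cc(Br)c1O | target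

**Step count**
Total steps: 4. Longest linear sequence: 3 steps (1 → 2 → 6 → 11, or equally 3 → 4 → 6 → 11).

**Steps most likely to fail**

Step 4. Bromine may attack the enol-ether double bond C2=C3 before the ketone enolizes toward C6. That would leave a vinylic bromine at C3 which is carried into ring B as a third bromine. Hydrogen bromide may also cleave the aryl enol ether before aromatization. The fallback separates oxidation from halogenation and sets out from 6. LiN(SiMe3)2 (THF, −78 °C) should form the cross-conjugated enolate at C6, and PhSeCl traps it as 6-(phenylselanyl)-2-(2,3,4-tribromo-6-methoxyphenoxy)cyclohex-2-en-1-one F1. H2O2 with pyridine (CH2Cl2, 0 → 25 °C) oxidizes this to the selenoxide 6-(phenylseleninyl)-2-(2,3,4-tribromo-6-methoxyphenoxy)cyclohex-2-en-1-one F2. Syn-elimination of F2 gives dienone 8 and, after tautomerization, phenol 9, which is isolated this time. Phenol 9 is then brominated with Br2 (2.05 equiv, AcOH, 0 → 20 °C) through 10, and the route is rejoined at 11.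

Step 3. The di-ortho-substituted, weakly nucleophilic phenoxide may open the epoxide too slowly, so that base-induced isomerization and self-condensation of the epoxy ketone consume it; attack may also stray to C3. The fallback avoids the epoxide and sets out from 2. Alkylation with 2-chlorocyclohexanone (K2CO3, KI cat., DMF, 60 °C), an SN2 displacement on an alpha-halo ketone, should give 2-(2,3,4-tribromo-6-methoxyphenoxy)cyclohexan-1-one F3. F3 is then treated with Br2 (4.4 equiv, AcOH, 20 → 70 °C). Two cycles of alpha-bromination and dehydrobromination should lead to phenol 9 in the flask whichever alpha carbon is brominated first, and the remaining two equivalents brominate it through 10. The route is rejoined at 11.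

Step 1. Stoichiometric control may be lost, with bromination of the fourth ring carbon, oxidative demethylation by excess bromine, or a stalled third bromination giving mixtures. The fallback stages the halogenation with a protecting group and sets out from 1. Acetylation (Ac2O, pyridine, 25 °C) gives 2-methoxyphenyl acetate F4. With the phenol masked the methoxy group controls, and NBS (MeCN, 25 °C) should place one bromine para to OMe, giving 5-bromo-2-methoxyphenyl acetate F5. Methanolysis (K2CO3, MeOH, 25 °C) frees 5-bromo-2-methoxyphenol F6. The free phenol then takes exactly two bromines (Br2, 2.05 equiv, AcOH, 10 °C) para and ortho to OH, and the route is rejoined at 2.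

**Further compounds**
F1 | step 4 | 6-(phenylselanyl)-2-(2,3,4-tribromo-6-methoxyphenoxy)cyclohex-2-en-1-one (racemic) | COc1cc(Br)c(Br)c(Br)c1OC1=CCCC([Se]c2ccccc2)C1=O
F2 | step 4 | 6-(phenylseleninyl)-2-(2,3,4-tribromo-6-methoxyphenoxy)cyclohex-2-en-1-one (mixture of diastereomers) | COc1cc(Br)c(Br)c(Br)c1OC1=CCCC([Se](=O)c2ccccc2)C1=O
F3 | step 3 | 2-(2,3,4-tribromo-6-methoxyphenoxy)cyclohexan-1-one (racemic) | COc1cc(Br)c(Br)c(Br)c1OC1CCCCC1=O
F4 | step 1 | 2-methoxyphenyl acetate | COc1ccccc1OC(C)=O
F5 | step 1 | 5-bromo-2-methoxyphenyl acetate | COc1ccc(Br)cc1OC(C)=O
F6 | step 1 | 5-bromo-2-methoxyphenol | COc1ccc(Br)cc1O
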